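I commit to one hand-read number before any fitting. Here is the flask, what was run before it, and what is asked:

common to all: substrate 0.28 M; temperature −20 °C
- grey: partner 0.504 M; the very flask that is asked about, followed so far
- ochre: partner 0.25 M; run made earlier
- flask: partner 0.504 M; time 12 h

- grey (time / min: target / %, substrate / %): 40.0: 9.8, 0.3; 120: 9.2, 0.1; 180: 9.0, 0.1; 300: 9.7, 0; 480: 9.2, 0.3; 600: 9.1, 0.1
- ochre (time / min: target / %, substrate / %): 2.00: 58.1, 4.8; 5.00: 54.5, 0; 10.0: 34.8, 0; 15.0: 22.5, 0; 20.0: 15.7, 0; 30.0: 10.5, 0

(readings scatter by 0.3 percentage points)

- eta: at 12 h add partner, 100 % of the amount charged, then wait 25 h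
- theta: change nothing and wait 25 h more
- alpha: at 12 h raise the temperature by 25 K, then wait 25 h
- zeta: at 12 h take out 90 % of the target then present, then wait 25 h

- target that was removed still counts
- additions bring no volume worth counting
- the earlier runs do not show what temperature does; that part of a forecast is a guess

- target, in percent of the substrate first charged, at 12 h
- which option adds most target ("none" when 2 percentage points or less is all one gets) (eta / theta / alpha / zeta / none)
- target present, with what was taken out counted in, in percent of the substrate first charged, after eta
- target present, with what was taken out counted in, in percent of the substrate first charged, after zeta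

- Grey's target readings from 40.0 min to 600 min are flat and average 9.33 %. I call this f, the plateau share: the chance that a molecule which has passed through the reaction stands as target at a given moment. The rest sits in some unseen form.
- In grey, partner at 0.504 M is more than substrate at 0.28 M, so substrate is the limiting reagent, and it reads 0.1 % at 600 min.
- Ochre looks nearly the same, but its partner at 0.25 M is less than its substrate, so I count partner as the limit on ochre's pool, which I put at 89.3 % of the charge. The same fork then puts ochre's floor at 8.33 %.
- Ochre's target reads 58.1 % at 2.00 min and is still falling at 10.5 % at 30.0 min. Measured above that floor, the fall has a half-time of about 5.42 min.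
- That half-time is far shorter than 12 h, so I expect grey to stand at f at 12 h, and at −20 °C to return to f of its pool after target is taken out.
- Theta therefore gains nothing by my reckoning, and neither does eta, since grey's substrate reads 0.1 % at 600 min, less than the scatter of 0.3 percentage points. Zeta banks 8.40 %, and f of the remainder re-forms, for a total of 16.9 %, a gain of 7.6 points.
- My f holds at −20 °C. What alpha does to it is a guess, so I bank zeta and leave alpha open.
- The forecast gives 9.3 % now, 9.3 % after eta and 16.9 % after zeta, and picks zeta, judging warming “unlikely to help much”.

    target ⇌ isomer of the product (K = 10.0, k = 0.00202 /s, Ea = 76.0 kJ/mol, ΔH = −31.0 kJ/mol)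
    substrate → intermediate (k = 0.0254 /s, Ea = 59.0 kJ/mol)
    partner + intermediate → target (k = 0.130 /M/s, Ea = 47.0 kJ/mol)
    (constants at −20 °C)

- Grey holds 9.09 % target at 12 h beside 90.9 % isomer of the product, the unseen form. Zeta adds 7.4 points and reaches 16.5 %, but alpha adds most, 18 points. The neighbour at −5 °C, with the same amounts, holds 18.6 % target at 12 h, more than grey's 9.09 %. The neighbour charged with 1.1 M substrate has its partner at 0 %, and there f times partner charge over substrate charge gives 4.28 %, while that flask holds 4.17 %.

The data were computed from invented constants, and the scatter is random.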